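**Plan**

1. Numbering: butenolide O1, C2(=O), C3, C4 (its CH2OH is C4′), C5; chain C6–C20, with C8′ and C20′ the hydroxymethyl carbons on C8 and C20. The retrosynthesis cuts C3=C4 and O1–C2 (intramolecular Horner–Wadsworth–Emmons of a C5 phosphonoacetate onto a C4 ketone), then C7=C8 (ring-closing metathesis), then the tether ester C5–O–C8′, the C9–C10 bond (allylic alkylation) and C5–C6 (allylation of a glyceraldehyde).
2. Enabling feature: the C5 oxygen and C8′ are cis across the trisubstituted C7=C8 alkene, so the six atoms O–C5–C6–C7=C8–C8′ can be held as a 5,6-dihydro-2H-pyran-2-one ring with C8′ as carbonyl; that ring admits only the required cis (7Z) geometry.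
3. Forward: farnesol is oxidised at its remote (E)-methyl group and extended by a 2-methyleneallyl unit to the 2-alkylacrylic acid (C8′–C20′); (S)-glyceraldehyde acetonide is allylated (C4′–C7); esterification and metathesis close the six-membered lactone, which is reduced open to the Z-diol; the butenolide, the only ring of the target, is closed last.
4. Stereochemistry: C5 (R) comes from a matched, anti-selective allylboration of (S)-glyceraldehyde acetonide (the C4 centre is later oxidised away); 7Z from the lactone ring; 11E and 15E from farnesol; 19E from E-selective SeO2 oxidation.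

Key step: step 11

Abbreviations: TBDPSO = tert-butyldiphenylsilyloxy; TBSO = tert-butyldimethylsilyloxy; Ipc = isopinocampheyl; DMP = Dess–Martin periodinane; PMB = 4-methoxybenzyl.
Assumption: commercial aldehyde 12 oligomerises on storage and is taken to be freshly distilled before step 9.

**Step 1**
Reactants: 1 (2E,6E)-farnesol
Product: 2 (2E,6E)-farnesyl acetate
Conditions: Ac2O, Et3N, DMAP (cat.), CH2Cl2, 0 °C to rt
Reagents that add atoms: acetic anhydride CC(=O)OC(C)=O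
Why: DMAP-catalysed O-acetylation of the primary allylic alcohol is routine; the acetate masks the future C10 oxygen and deactivates the neighbouring alkene towards the next oxidation.

**Step 2**
Reactants: 2 (2E,6E)-farnesyl acetate
Product: 3 (2E,6E,10E)-12-hydroxy-3,7,11-trimethyldodeca-2,6,10-trien-1-yl acetate
Conditions: SeO2 (cat.), t-BuOOH, salicylic acid (cat.), CH2Cl2, 0 °C to rt
Reagents that add atoms: tert-butyl hydroperoxide CC(C)(C)OO (oxygen relayed by catalytic selenium dioxide O=[Se]=O)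
Why: Catalytic SeO2 allylic oxidation (ene reaction, then [2,3]-sigmatropic shift) should attack the most electron-rich, remote trisubstituted alkene at its (E)-methyl group, giving the E primary allylic alcohol (future C19=C20 and C20′).

**Step 3**
Reactants: 3 (2E,6E,10E)-12-hydroxy-3,7,11-trimethyldodeca-2,6,10-trien-1-yl acetate
Product: 4 (2E,6E,10E)-12-(TBDPSO)-3,7,11-trimethyldodeca-2,6,10-trien-1-yl acetate
Conditions: TBDPSCl, imidazole, CH2Cl2, rt
Reagents that add atoms: tert-butyl(chloro)diphenylsilane CC(C)(C)[Si](Cl)(c1ccccc1)c1ccccc1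
Why: Imidazole-promoted silylation of the primary allylic alcohol installs an acid-robust silyl ether that should last to the final step.

**Step 4**
Reactants: 4 (2E,6E,10E)-12-(TBDPSO)-3,7,11-trimethyldodeca-2,6,10-trien-1-yl acetate
Product: 5 (2E,6E,10E)-12-(TBDPSO)-3,7,11-trimethyldodeca-2,6,10-trien-1-ol
Conditions: K2CO3 (cat.), MeOH, rt
Reagents that add atoms: none
Why: Base-catalysed transesterification with methanol removes the acetate while the TBDPS ether is inert to carbonate.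

**Step 5**
Reactants: 5 (2E,6E,10E)-12-(TBDPSO)-3,7,11-trimethyldodeca-2,6,10-trien-1-ol
Product: 6 (2E,6E,10E)-1-bromo-12-(TBDPSO)-3,7,11-trimethyldodeca-2,6,10-triene
Conditions: CBr4, PPh3, CH2Cl2, 0 °C
Reagents that add atoms: carbon tetrabromide BrC(Br)(Br)Br
Why: Appel bromination displaces the alkoxyphosphonium ion by SN2 at the primary allylic carbon under neutral conditions that keep the silyl ether and the alkene geometry.

**Step 6**
Reactants: 6 (2E,6E,10E)-1-bromo-12-(TBDPSO)-3,7,11-trimethyldodeca-2,6,10-triene; 7 2-methylprop-2-en-1-ol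
Product: 9 (5E,9E,13E)-15-(TBDPSO)-6,10,14-trimethyl-2-methylidenepentadeca-5,9,13-trien-1-ol, via dilithio dianion of 2-methylprop-2-en-1-ol 8 (not isolated)
Conditions: 7, n-BuLi (2 equiv per 7), TMEDA, Et2O, 0 °C to rt; then 6, THF, −78 to 0 °C
Reagents that add atoms: none
Why: Allylic lithiation of the lithium alkoxide gives a dianion whose two carbanion termini are equivalent, and its C-alkylation by SN2 at the primary allylic bromide (known alkylation of the methallyl alcohol dianion) should form the C9–C10 bond.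

**Step 7**
Reactants: 9 (5E,9E,13E)-15-(TBDPSO)-6,10,14-trimethyl-2-methylidenepentadeca-5,9,13-trien-1-ol
Product: 10 (5E,9E,13E)-15-(TBDPSO)-6,10,14-trimethyl-2-methylidenepentadeca-5,9,13-trienal
Conditions: DMP, CH2Cl2, 0 °C to rt; used without storage
Reagents that add atoms: none
Why: Dess–Martin oxidation converts the primary allylic alcohol to the 2-substituted propenal without touching the alkenes or the silyl ether.

**Step 8**
Reactants: 10 (5E,9E,13E)-15-(TBDPSO)-6,10,14-trimethyl-2-methylidenepentadeca-5,9,13-trienal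
Product: 11 (5E,9E,13E)-15-(TBDPSO)-6,10,14-trimethyl-2-methylidenepentadeca-5,9,13-trienoic acid
Conditions: NaClO2, NaH2PO4, 2-methylbut-2-ene (excess), t-BuOH/H2O, 0 °C to rt
Reagents that add atoms: sodium chlorite [Na+].[O-]Cl=O
Why: Pinnick oxidation takes the enal to the 2-alkylacrylic acid, and the alkene scavenger removes hypochlorous acid before it can attack the trisubstituted alkenes.

**Step 9**
Reactants: 12 (S)-2,2-dimethyl-1,3-dioxolane-4-carbaldehyde
Product: 14 (R)-1-[(S)-2,2-dimethyl-1,3-dioxolan-4-yl]but-3-en-1-ol, via diisopinocampheylborinate ester of the product 13 (not isolated)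
Conditions: (+)-Ipc2BOMe [(−)-α-pinene series], allylMgBr, Et2O, −78 °C to rt; then 12, −78 °C; NaOH, H2O2, rt
Reagents that add atoms: allylmagnesium bromide C=CC[Mg]Br
Why: Brown allylboration through a chair Zimmerman–Traxler transition state should deliver allyl to the re face of the aldehyde, the face also preferred by the α-alkoxy centre (Felkin–Anh, anti), so reagent and substrate control are matched and set C5 as R, anti to the C4 oxygen.

**Step 10**
Reactants: 11 (5E,9E,13E)-15-(TBDPSO)-6,10,14-trimethyl-2-methylidenepentadeca-5,9,13-trienoic acid; 14 (R)-1-[(S)-2,2-dimethyl-1,3-dioxolan-4-yl]but-3-en-1-ol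
Product: 15 (R)-1-[(S)-2,2-dimethyl-1,3-dioxolan-4-yl]but-3-en-1-yl (5E,9E,13E)-15-(TBDPSO)-6,10,14-trimethyl-2-methylidenepentadeca-5,9,13-trienoate
Conditions: DCC, DMAP (cat.), CH2Cl2, 0 °C to rt
Reagents that add atoms: none
Why: Steglich esterification couples the acid and the secondary alcohol under neutral conditions that tolerate acetonide and silyl ether; C5 keeps its configuration because its C–O bond is not broken.

**Step 11**
Reactants: 15 (R)-1-[(S)-2,2-dimethyl-1,3-dioxolan-4-yl]but-3-en-1-yl (5E,9E,13E)-15-(TBDPSO)-6,10,14-trimethyl-2-methylidenepentadeca-5,9,13-trienoate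
Product: 16 (R)-3-[(3E,7E,11E)-13-(TBDPSO)-4,8,12-trimethyltrideca-3,7,11-trien-1-yl]-6-[(S)-2,2-dimethyl-1,3-dioxolan-4-yl]-5,6-dihydro-2H-pyran-2-one
Conditions: second-generation Grubbs catalyst (H2IMes)(PCy3)Cl2Ru=CHPh (10 mol %), CH2Cl2, high dilution, 40 °C
Reagents that add atoms: none
Why: The catalyst should initiate at the only monosubstituted alkene, and the Ru alkylidene at C7 then adds to the tethered 1,1-disubstituted acrylate C8=CH2 through a ruthenacyclobutane ([2+2]) whose cycloreversion expels ethene and forms C7=C8. The closest known reaction type is ring-closing metathesis of 2-substituted acrylates of homoallylic alcohols to 3-substituted 5,6-dihydro-2H-pyran-2-ones. The one ring formed closes as a six-membered unsaturated lactone with the new alkene endocyclic, a size that holds only the cis alkene, so C6 and the carbonyl carbon C8′ end cis and C9 trans. No stereocentre is created, and C5 (R) and the dioxolane centre are spectators. The step needs site selectivity among five alkenes: the three chain alkenes are trisubstituted and slow, their 1,5-relationship to each other and to the acrylate would lead only to cyclobutenes, and closure from C7 onto C11=C12 would need a nine-membered ring. High dilution should suppress cross-metathesis of the vinyl group between molecules.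

**Step 12**
Reactants: 16 (R)-3-[(3E,7E,11E)-13-(TBDPSO)-4,8,12-trimethyltrideca-3,7,11-trien-1-yl]-6-[(S)-2,2-dimethyl-1,3-dioxolan-4-yl]-5,6-dihydro-2H-pyran-2-one
Product: 17 (1R,3Z,7E,11E,15E)-17-(TBDPSO)-1-[(S)-2,2-dimethyl-1,3-dioxolan-4-yl]-4-(hydroxymethyl)-8,12,16-trimethylheptadeca-3,7,11,15-tetraen-1-ol
Conditions: i-Bu2AlH (excess), CH2Cl2, −78 to 0 °C; aq. potassium sodium tartrate
Reagents that add atoms: none
Why: 1,2-Hydride reduction of the unsaturated lactone through the lactol aluminate opens the ring to the diol, freeing C8′ as CH2OH and the C5 hydroxyl while the ring-fixed Z alkene is untouched.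

**Step 13**
Reactants: 17 (1R,3Z,7E,11E,15E)-17-(TBDPSO)-1-[(S)-2,2-dimethyl-1,3-dioxolan-4-yl]-4-(hydroxymethyl)-8,12,16-trimethylheptadeca-3,7,11,15-tetraen-1-ol
Product: 18 (1R,3Z,7E,11E,15E)-17-(TBDPSO)-4-[(TBDPSO)methyl]-1-[(S)-2,2-dimethyl-1,3-dioxolan-4-yl]-8,12,16-trimethylheptadeca-3,7,11,15-tetraen-1-ol
Conditions: TBDPSCl (1 equiv), imidazole, CH2Cl2, 0 °C
Reagents that add atoms: tert-butyl(chloro)diphenylsilane CC(C)(C)[Si](Cl)(c1ccccc1)c1ccccc1
Why: The bulky silyl chloride should react with the primary allylic C8′ hydroxyl and leave the hindered secondary C5 hydroxyl next to the dioxolane free (kinetic selective silylation).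

**Step 14**
Reactants: 18 (1R,3Z,7E,11E,15E)-17-(TBDPSO)-4-[(TBDPSO)methyl]-1-[(S)-2,2-dimethyl-1,3-dioxolan-4-yl]-8,12,16-trimethylheptadeca-3,7,11,15-tetraen-1-ol
Product: 19 (1R,3Z,7E,11E,15E)-17-(TBDPSO)-4-[(TBDPSO)methyl]-1-[(S)-2,2-dimethyl-1,3-dioxolan-4-yl]-8,12,16-trimethylheptadeca-3,7,11,15-tetraen-1-yl 2-(diethoxyphosphoryl)acetate
Conditions: (EtO)2P(O)CH2CO2H, DCC, DMAP (cat.), CH2Cl2, 0 °C to rt
Reagents that add atoms: 2-(diethoxyphosphoryl)acetic acid CCOP(=O)(CC(=O)O)OCC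
Why: Steglich esterification places C2 and C3 of the butenolide on the C5 oxygen and at the same time protects that oxygen during the later C4 oxidation.

**Step 15**
Reactants: 19 (1R,3Z,7E,11E,15E)-17-(TBDPSO)-4-[(TBDPSO)methyl]-1-[(S)-2,2-dimethyl-1,3-dioxolan-4-yl]-8,12,16-trimethylheptadeca-3,7,11,15-tetraen-1-yl 2-(diethoxyphosphoryl)acetate
Product: 20 (2S,3R,5Z,9E,13E,17E)-19-(TBDPSO)-6-[(TBDPSO)methyl]-1,2-dihydroxy-10,14,18-trimethylnonadeca-5,9,13,17-tetraen-3-yl 2-(diethoxyphosphoryl)acetate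
Conditions: AcOH/H2O (4:1), THF, 40 °C; crude diol used at once
Reagents that add atoms: none
Why: Mild aqueous acid hydrolyses the terminal isopropylidene acetal while primary TBDPS ethers, the ester and the trisubstituted alkenes are inert, and the weakly acidic medium keeps 1,2-acyl migration slow.

**Step 16**
Reactants: 20 (2S,3R,5Z,9E,13E,17E)-19-(TBDPSO)-6-[(TBDPSO)methyl]-1,2-dihydroxy-10,14,18-trimethylnonadeca-5,9,13,17-tetraen-3-yl 2-(diethoxyphosphoryl)acetate
Product: 21 (2S,3R,5Z,9E,13E,17E)-1-(TBSO)-19-(TBDPSO)-6-[(TBDPSO)methyl]-2-hydroxy-10,14,18-trimethylnonadeca-5,9,13,17-tetraen-3-yl 2-(diethoxyphosphoryl)acetate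
Conditions: TBSCl (1.1 equiv), imidazole, CH2Cl2, −20 to 0 °C
Reagents that add atoms: tert-butyl(chloro)dimethylsilane CC(C)(C)[Si](C)(C)Cl
Why: Kinetic silylation distinguishes the primary C4′ hydroxyl from the secondary C4 hydroxyl, leaving only C4–OH for oxidation.

**Step 17**
Reactants: 21 (2S,3R,5Z,9E,13E,17E)-1-(TBSO)-19-(TBDPSO)-6-[(TBDPSO)methyl]-2-hydroxy-10,14,18-trimethylnonadeca-5,9,13,17-tetraen-3-yl 2-(diethoxyphosphoryl)acetate
Product: 22 (3R,5Z,9E,13E,17E)-1-(TBSO)-19-(TBDPSO)-6-[(TBDPSO)methyl]-10,14,18-trimethyl-2-oxononadeca-5,9,13,17-tetraen-3-yl 2-(diethoxyphosphoryl)acetate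
Conditions: DMP, CH2Cl2, 0 °C to rt
Reagents that add atoms: none
Why: Dess–Martin oxidation converts the secondary C4 carbinol to the ketone under near-neutral conditions that should not enolise the adjacent C5 centre.

**Step 18**
Reactants: 22 (3R,5Z,9E,13E,17E)-1-(TBSO)-19-(TBDPSO)-6-[(TBDPSO)methyl]-10,14,18-trimethyl-2-oxononadeca-5,9,13,17-tetraen-3-yl 2-(diethoxyphosphoryl)acetate
Product: 23 (R)-4-[(TBSO)methyl]-5-[(2Z,6E,10E,14E)-16-(TBDPSO)-3-[(TBDPSO)methyl]-7,11,15-trimethylhexadeca-2,6,10,14-tetraen-1-yl]furan-2(5H)-one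
Conditions: LiCl, i-Pr2NEt, MeCN, 0 °C to rt
Reagents that add atoms: none
Why: Intramolecular Horner–Wadsworth–Emmons olefination under Masamune–Roush conditions: the lithium-chelated phosphonate carbanion adds to the adjacent C4 ketone in a five-membered closure and loses diethyl phosphate to form C3=C4, and the weak amine base is chosen to spare the C5 centre.

**Step 19**
Reactants: 23 (R)-4-[(TBSO)methyl]-5-[(2Z,6E,10E,14E)-16-(TBDPSO)-3-[(TBDPSO)methyl]-7,11,15-trimethylhexadeca-2,6,10,14-tetraen-1-yl]furan-2(5H)-one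
Product: 24 Hippolide F
Conditions: HF·pyridine, pyridine, THF, 0 °C to rt
Reagents that add atoms: none
Why: Fluoride-driven desilylation under buffered, non-basic conditions should remove the TBS and both primary TBDPS ethers without deprotonating the base-sensitive C5 position of the butenolide.

**Compound list**

1 | (2E,6E)-farnesol | CC(C)=CCC/C(C)=C/CC/C(C)=C/CO | starting material
2 | (2E,6E)-farnesyl acetate | CC(C)=CCC/C(C)=C/CC/C(C)=C/COC(C)=O | intermediate
3 | (2E,6E,10E)-12-hydroxy-3,7,11-trimethyldodeca-2,6,10-trien-1-yl acetate | C/C(=C\CC/C(C)=C/CC/C(C)=C/COC(C)=O)CO | intermediate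
4 | (2E,6E,10E)-12-(TBDPSO)-3,7,11-trimethyldodeca-2,6,10-trien-1-yl acetate | C/C(=C\CC/C(C)=C/CC/C(C)=C/COC(C)=O)CO[Si](c1ccccc1)(c1ccccc1)C(C)(C)C | intermediate
5 | (2E,6E,10E)-12-(TBDPSO)-3,7,11-trimethyldodeca-2,6,10-trien-1-ol | C/C(=C\CC/C(C)=C/CC/C(C)=C/CO)CO[Si](c1ccccc1)(c1ccccc1)C(C)(C)C | intermediate
6 | (2E,6E,10E)-1-bromo-12-(TBDPSO)-3,7,11-trimethyldodeca-2,6,10-triene | C/C(=C\CC/C(C)=C/CC/C(C)=C/CBr)CO[Si](c1ccccc1)(c1ccccc1)C(C)(C)C | intermediate
7 | 2-methylprop-2-en-1-ol | C=C(C)CO | starting material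
8 | dilithio dianion of 7, lithium 2-(lithiomethyl)prop-2-en-1-olate | [Li]CC(=C)CO[Li] | intermediate
9 | (5E,9E,13E)-15-(TBDPSO)-6,10,14-trimethyl-2-methylidenepentadeca-5,9,13-trien-1-ol | C/C(=C\CC/C(C)=C/CC/C(C)=C/CCC(=C)CO)CO[Si](c1ccccc1)(c1ccccc1)C(C)(C)C | intermediate
10 | (5E,9E,13E)-15-(TBDPSO)-6,10,14-trimethyl-2-methylidenepentadeca-5,9,13-trienal | C/C(=C\CC/C(C)=C/CC/C(C)=C/CCC(=C)C=O)CO[Si](c1ccccc1)(c1ccccc1)C(C)(C)C | intermediate
11 | (5E,9E,13E)-15-(TBDPSO)-6,10,14-trimethyl-2-methylidenepentadeca-5,9,13-trienoic acid | C/C(=C\CC/C(C)=C/CC/C(C)=C/CCC(=C)C(=O)O)CO[Si](c1ccccc1)(c1ccccc1)C(C)(C)C | intermediate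
12 | (S)-2,2-dimethyl-1,3-dioxolane-4-carbaldehyde, (S)-glyceraldehyde acetonide | O=C[C@@H]1COC(C)(C)O1 | starting material
13 | (R)-1-[(S)-2,2-dimethyl-1,3-dioxolan-4-yl]but-3-en-1-yl diisopinocampheylborinate, Ipc of the (−)-α-pinene series | C=CC[C@@H](OB([C@H]2C[C@H]3C[C@@H]([C@@H]2C)C3(C)C)[C@H]2C[C@H]3C[C@@H]([C@@H]2C)C3(C)C)[C@@H]1COC(C)(C)O1 | intermediate
14 | (R)-1-[(S)-2,2-dimethyl-1,3-dioxolan-4-yl]but-3-en-1-ol | C=CC[C@@H](O)[C@@H]1COC(C)(C)O1 | intermediate
15 | (R)-1-[(S)-2,2-dimethyl-1,3-dioxolan-4-yl]but-3-en-1-yl (5E,9E,13E)-15-(TBDPSO)-6,10,14-trimethyl-2-methylidenepentadeca-5,9,13-trienoate | C/C(=C\CC/C(C)=C/CC/C(C)=C/CCC(=C)C(=O)O[C@H](CC=C)[C@@H]1COC(C)(C)O1)CO[Si](c1ccccc1)(c1ccccc1)C(C)(C)C | intermediate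
16 | (R)-3-[(3E,7E,11E)-13-(TBDPSO)-4,8,12-trimethyltrideca-3,7,11-trien-1-yl]-6-[(S)-2,2-dimethyl-1,3-dioxolan-4-yl]-5,6-dihydro-2H-pyran-2-one | C/C(=C\CC/C(C)=C/CC/C(C)=C/CCC1=CC[C@H]([C@@H]2COC(C)(C)O2)OC1=O)CO[Si](c1ccccc1)(c1ccccc1)C(C)(C)C | intermediate
17 | (1R,3Z,7E,11E,15E)-17-(TBDPSO)-1-[(S)-2,2-dimethyl-1,3-dioxolan-4-yl]-4-(hydroxymethyl)-8,12,16-trimethylheptadeca-3,7,11,15-tetraen-1-ol | C/C(=C\CC/C(C)=C/CC/C(C)=C/CC/C(=C/C[C@@H](O)[C@@H]1COC(C)(C)O1)CO)CO[Si](c1ccccc1)(c1ccccc1)C(C)(C)C | intermediate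
18 | (1R,3Z,7E,11E,15E)-17-(TBDPSO)-4-[(TBDPSO)methyl]-1-[(S)-2,2-dimethyl-1,3-dioxolan-4-yl]-8,12,16-trimethylheptadeca-3,7,11,15-tetraen-1-ol | C/C(=C\CC/C(C)=C/CC/C(C)=C/CC/C(=C/C[C@@H](O)[C@@H]1COC(C)(C)O1)CO[Si](c1ccccc1)(c1ccccc1)C(C)(C)C)CO[Si](c1ccccc1)(c1ccccc1)C(C)(C)C | intermediate
19 | (1R,3Z,7E,11E,15E)-17-(TBDPSO)-4-[(TBDPSO)methyl]-1-[(S)-2,2-dimethyl-1,3-dioxolan-4-yl]-8,12,16-trimethylheptadeca-3,7,11,15-tetraen-1-yl 2-(diethoxyphosphoryl)acetate | C/C(=C\CC/C(C)=C/CC/C(C)=C/CC/C(=C/C[C@@H](OC(=O)CP(=O)(OCC)OCC)[C@@H]1COC(C)(C)O1)CO[Si](c1ccccc1)(c1ccccc1)C(C)(C)C)CO[Si](c1ccccc1)(c1ccccc1)C(C)(C)C | intermediate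
20 | (2S,3R,5Z,9E,13E,17E)-19-(TBDPSO)-6-[(TBDPSO)methyl]-1,2-dihydroxy-10,14,18-trimethylnonadeca-5,9,13,17-tetraen-3-yl 2-(diethoxyphosphoryl)acetate | C/C(=C\CC/C(C)=C/CC/C(C)=C/CC/C(=C/C[C@@H](OC(=O)CP(=O)(OCC)OCC)[C@@H](O)CO)CO[Si](c1ccccc1)(c1ccccc1)C(C)(C)C)CO[Si](c1ccccc1)(c1ccccc1)C(C)(C)C | intermediate
21 | (2S,3R,5Z,9E,13E,17E)-1-(TBSO)-19-(TBDPSO)-6-[(TBDPSO)methyl]-2-hydroxy-10,14,18-trimethylnonadeca-5,9,13,17-tetraen-3-yl 2-(diethoxyphosphoryl)acetate | C/C(=C\CC/C(C)=C/CC/C(C)=C/CC/C(=C/C[C@@H](OC(=O)CP(=O)(OCC)OCC)[C@@H](O)CO[Si](C)(C)C(C)(C)C)CO[Si](c1ccccc1)(c1ccccc1)C(C)(C)C)CO[Si](c1ccccc1)(c1ccccc1)C(C)(C)C | intermediate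
22 | (3R,5Z,9E,13E,17E)-1-(TBSO)-19-(TBDPSO)-6-[(TBDPSO)methyl]-10,14,18-trimethyl-2-oxononadeca-5,9,13,17-tetraen-3-yl 2-(diethoxyphosphoryl)acetate | C/C(=C\CC/C(C)=C/CC/C(C)=C/CC/C(=C/C[C@@H](OC(=O)CP(=O)(OCC)OCC)C(=O)CO[Si](C)(C)C(C)(C)C)CO[Si](c1ccccc1)(c1ccccc1)C(C)(C)C)CO[Si](c1ccccc1)(c1ccccc1)C(C)(C)C | intermediate
23 | (R)-4-[(TBSO)methyl]-5-[(2Z,6E,10E,14E)-16-(TBDPSO)-3-[(TBDPSO)methyl]-7,11,15-trimethylhexadeca-2,6,10,14-tetraen-1-yl]furan-2(5H)-one | C/C(=C\CC/C(C)=C/CC/C(C)=C/CC/C(=C/C[C@H]1OC(=O)C=C1CO[Si](C)(C)C(C)(C)C)CO[Si](c1ccccc1)(c1ccccc1)C(C)(C)C)CO[Si](c1ccccc1)(c1ccccc1)C(C)(C)C | intermediate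
24 | Hippolide F, (R)-4-(hydroxymethyl)-5-[(2Z,6E,10E,14E)-16-hydroxy-3-(hydroxymethyl)-7,11,15-trimethylhexadeca-2,6,10,14-tetraen-1-yl]furan-2(5H)-one | C/C(=C\CC/C(C)=C/CC/C(C)=C/CC/C(=C/C[C@H]1OC(=O)C=C1CO)CO)CO | target

**Step count and risks**

Total step count: 19. Longest linear sequence: 18 steps (1 to 24 through steps 1–8 and 10–19).

Steps most likely to fail:

Step 18. The base may enolise the α-acyloxy ketone before closure or deprotonate C5 of the butenolide after it, eroding the C5 configuration, and may also expel the allylic silyloxy group. The fallback closes the butenolide without base by ketenylidene annulation and sets out from 18. The C5 hydroxyl would be capped (NaH, PMBCl, Bu4NI, THF/DMF) as the 4-methoxybenzyl ether F1. The acetonide would be hydrolysed as in step 15 to the diol F2, the primary hydroxyl silylated (TBSCl, imidazole) to the TBS ether F3, and the C4 carbinol oxidised with DMP to the ketone F4. DDQ in wet CH2Cl2 at pH 7 would then free the α-hydroxy ketone F5. With Ph3P=C=C=O in toluene at 80 °C, F5 should be acylated on oxygen and close by intramolecular Wittig reaction, coming back to the route at 23. An ether on the C5 oxygen also cannot migrate while the 1,2-diol is free.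

Step 6. Metalation of the alkoxide may be incomplete, and the dianion may attack the bromide in the SN2′ sense or act as a base, so that little of the linear product forms. The fallback inverts the polarity and sets out from 6. PhSO2Na in DMF would give the allylic phenyl sulfone F6. Its lithio derivative (n-BuLi, THF, −78 °C) would be alkylated with ethyl 2-(bromomethyl)acrylate to the sulfonyl ester F7. i-Bu2AlH would reduce the ester to the hydroxy sulfone F8, and reductive desulfonylation with LiBHEt3 and catalytic PdCl2(dppp) would come back to the route at 9.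

Step 11. Closure onto the electron-poor, 1,1-disubstituted acrylate may be slow, so that cross-metathesis of the vinyl group between molecules and catalyst decay take over. The fallback forms the same C7=C8 bond on a silicon tether that keeps both alkenes electron-rich; it sets out from 14 and 9. Sequential silylation with Ph2SiCl2 (Et3N, DMAP, CH2Cl2; 14 first, then 9) would give the mixed diphenylsilylene bis-ether F9. Ring-closing metathesis with the same ruthenium catalyst would close the eight-membered cyclic silylene ether F10, a ring that again holds only the cis alkene. K2CO3 in MeOH would cleave the silylene and come back to the route at 17, passing by steps 7, 8, 10 and 12.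

**Further compounds**

F1 | step 18 | 4-methoxybenzyl ether of 18 at the C5 oxygen (C5 R, acetonide and both TBDPS ethers kept) | C/C(=C\CC/C(C)=C/CC/C(C)=C/CC/C(=C/C[C@@H](OCc1ccc(OC)cc1)[C@@H]1COC(C)(C)O1)CO[Si](c1ccccc1)(c1ccccc1)C(C)(C)C)CO[Si](c1ccccc1)(c1ccccc1)C(C)(C)C
F2 | step 18 | C4,C4′-diol from F1 by acetonide removal (C4 S, C5 R) | C/C(=C\CC/C(C)=C/CC/C(C)=C/CC/C(=C/C[C@@H](OCc1ccc(OC)cc1)[C@@H](O)CO)CO[Si](c1ccccc1)(c1ccccc1)C(C)(C)C)CO[Si](c1ccccc1)(c1ccccc1)C(C)(C)C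
F3 | step 18 | C4′-O-TBS ether of F2 with free C4 hydroxyl | C/C(=C\CC/C(C)=C/CC/C(C)=C/CC/C(=C/C[C@@H](OCc1ccc(OC)cc1)[C@@H](O)CO[Si](C)(C)C(C)(C)C)CO[Si](c1ccccc1)(c1ccccc1)C(C)(C)C)CO[Si](c1ccccc1)(c1ccccc1)C(C)(C)C
F4 | step 18 | C4 ketone from F3 (C5 R, PMB ether on the C5 oxygen) | C/C(=C\CC/C(C)=C/CC/C(C)=C/CC/C(=C/C[C@@H](OCc1ccc(OC)cc1)C(=O)CO[Si](C)(C)C(C)(C)C)CO[Si](c1ccccc1)(c1ccccc1)C(C)(C)C)CO[Si](c1ccccc1)(c1ccccc1)C(C)(C)C
F5 | step 18 | α-hydroxy ketone from F4 (free C5 hydroxyl R, C4 ketone, C4′-O-TBS) | C/C(=C\CC/C(C)=C/CC/C(C)=C/CC/C(=C/C[C@@H](O)C(=O)CO[Si](C)(C)C(C)(C)C)CO[Si](c1ccccc1)(c1ccccc1)C(C)(C)C)CO[Si](c1ccccc1)(c1ccccc1)C(C)(C)C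
F6 | step 6 | tert-butyl{[(2E,6E,10E)-2,6,10-trimethyl-12-(phenylsulfonyl)dodeca-2,6,10-trien-1-yl]oxy}diphenylsilane | C/C(=C\CC/C(C)=C/CC/C(C)=C/CS(=O)(=O)c1ccccc1)CO[Si](c1ccccc1)(c1ccccc1)C(C)(C)C
F7 | step 6 | ethyl (5E,9E,13E)-15-(TBDPSO)-6,10,14-trimethyl-2-methylidene-4-(phenylsulfonyl)pentadeca-5,9,13-trienoate, racemic at C4 | C/C(=C\CC/C(C)=C/CC/C(C)=C/C(CC(=C)C(=O)OCC)S(=O)(=O)c1ccccc1)CO[Si](c1ccccc1)(c1ccccc1)C(C)(C)C
F8 | step 6 | (5E,9E,13E)-15-(TBDPSO)-6,10,14-trimethyl-2-methylidene-4-(phenylsulfonyl)pentadeca-5,9,13-trien-1-ol, racemic at C4 | C/C(=C\CC/C(C)=C/CC/C(C)=C/C(CC(=C)CO)S(=O)(=O)c1ccccc1)CO[Si](c1ccccc1)(c1ccccc1)C(C)(C)C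
F9 | step 11 | mixed diphenylsilylene bis-ether of the C5 oxygen of 14 and the C8′ oxygen of 9 | C/C(=C\CC/C(C)=C/CC/C(C)=C/CCC(=C)CO[Si](c1ccccc1)(c1ccccc1)O[C@H](CC=C)[C@@H]1COC(C)(C)O1)CO[Si](c1ccccc1)(c1ccccc1)C(C)(C)C
F10 | step 11 | eight-membered cyclic diphenylsilylene ether (1,3,2-dioxasilocine) with the Z C7=C8 alkene in the ring, C5 R, dioxolane S | C/C(=C\CC/C(C)=C/CC/C(C)=C/CC/C1=C/C[C@H]([C@@H]2COC(C)(C)O2)O[Si](c2ccccc2)(c2ccccc2)OC1)CO[Si](c1ccccc1)(c1ccccc1)C(C)(C)C
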